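**Assumptions (one line):** labdane numbering (C1–C20) is used for positions in the reasoning; compounds 1, 3, 4 and 14 are taken as purchasable; the CuH catalyst in step 4 is assumed to show its usual facial sense (otherwise the ligand antipode is used).

**Retrosynthetic overview**
1. C12–C13: Negishi coupling of a C12 alkylzinc with 3-bromofuran-2(5H)-one, done last.
2. C4 methyl and C20 acetate: one-pot ester-enolate methylation and O-acetylation on the trans-decalin.
3. Key disconnection C9–C10: Ti(III) radical opening of a C10 spiro-epoxide on ring A; the epoxide oxygen becomes the C20 oxygen, and ring B, C9, C10 and the exocyclic alkene form together (ring A first, then ring B).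
4. Ring A ketone: asymmetric CuH reduction of methyl 3-oxocyclohex-1-ene-1-carboxylate with in situ alkylation by an (E)-bromo chloride; epoxide by Corey–Chaykovsky.
5. Side-chain piece: Negishi carboalumination of 4-bromobut-1-yne, oxirane opening, Appel chlorination.

**Route**

Step 1
Reactants: 1 3-bromocyclohex-2-en-1-one
Product: 2 methyl 3-oxocyclohex-1-ene-1-carboxylate
Conditions: Pd(OAc)2 (3 mol %), dppp, CO (1 atm), MeOH, Et3N, DMF, 70 °C
Reagents that add atoms: carbon monoxide ([C-]#[O+]); methanol (CO)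
Why: Pd-catalysed alkoxycarbonylation of the vinyl bromide (oxidative addition, CO insertion, methanolysis) gives the β-carbomethoxy enone, and no stereocentre is formed.

Step 2
Reactants: 3 4-bromobut-1-yne; 4 oxirane
Product: 6 (3E)-6-bromo-4-methylhex-3-en-1-ol, via alkenylalane 5 (not isolated)
Conditions: Me3Al, Cp2ZrCl2 (25 mol %), CH2Cl2, 0 → 23 °C; then n-BuLi, THF, −78 °C; oxirane, −78 → 0 °C; aq. HCl
Reagents that add atoms: trimethylaluminium (C[Al](C)C)
Why: Negishi Zr-catalysed carboalumination adds Me–Al syn across the terminal alkyne with methyl on the internal carbon, and the derived alanate opens oxirane with retention, which fixes the (E)-trisubstituted C8=C9 alkene that later dictates the C9 configuration.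

Step 3
Reactants: 6 (3E)-6-bromo-4-methylhex-3-en-1-ol
Product: 7 (3E)-1-bromo-6-chloro-3-methylhex-3-ene
Conditions: PPh3, CCl4, CH2Cl2, 0 → 40 °C
Reagents that add atoms: carbon tetrachloride (ClC(Cl)(Cl)Cl)
Why: The Appel reaction converts the primary alcohol to the chloride under neutral conditions that leave the primary bromide and the alkene untouched, giving two halides of graded reactivity.

Step 4
Reactants: 2 methyl 3-oxocyclohex-1-ene-1-carboxylate; 7 (3E)-1-bromo-6-chloro-3-methylhex-3-ene
Product: 9 methyl (1R,2S)-2-[(3E)-6-chloro-3-methylhex-3-en-1-yl]-3-oxocyclohexane-1-carboxylate, via silyl enol ether 8 (not isolated)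
Conditions: Cu(OAc)2·H2O (3 mol %), (R)-DTBM-SEGPHOS, (EtO)2MeSiH, toluene, 0 °C; then 7, TBAT, NaI (20 mol %), THF, 0 → 23 °C; chromatography to remove the minor cis isomer
Reagents that add atoms: none
Why: Ligand-controlled asymmetric CuH conjugate reduction delivers hydride to the ester-bearing β-carbon to set C4 (R) and gives the regiodefined silyl enol ether, whose fluoride-liberated enolate is alkylated by the bromide end of 7 anti to the neighbouring ester (tandem 1,4-reduction/enolate alkylation), which sets the trans C5 (S) centre.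

Step 5
Reactants: 9 methyl (1R,2S)-2-[(3E)-6-chloro-3-methylhex-3-en-1-yl]-3-oxocyclohexane-1-carboxylate
Product: 10 methyl (4S,5R)-4-[(3E)-6-chloro-3-methylhex-3-en-1-yl]-1-oxaspiro[2.5]octane-5-carboxylate (both C3 epimers)
Conditions: Me3S+ I−, KHMDS, THF, −10 → 0 °C
Reagents that add atoms: trimethylsulfonium iodide (C[S+](C)C.[I-])
Why: Corey–Chaykovsky epoxidation with dimethylsulfonium methylide attacks only the ketone (ester, alkene and alkyl chloride are inert), and the mixed configuration at the new spiro carbon is irrelevant because that carbon becomes a planar radical in step 6.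

Step 6
Reactants: 10 methyl (4S,5R)-4-[(3E)-6-chloro-3-methylhex-3-en-1-yl]-1-oxaspiro[2.5]octane-5-carboxylate
Product: 11 methyl (1R,4aR,5S,8aS)-5-(2-chloroethyl)-4a-(hydroxymethyl)-6-methylidenedecahydronaphthalene-1-carboxylate
Conditions: Cp2TiCl2 (2.5 equiv), Mn dust, THF (degassed, 0.02 M, slow addition of 10), 23 °C; 1 M HCl work-up
Reagents that add atoms: none
Why: Cp2TiCl opens the 2,2-disubstituted epoxide homolytically (Nugent–RajanBabu) to the tertiary C10 radical bearing CH2O–Ti, which closes 6-endo onto the (E)-alkene through a chair transition state with the C5 tether equatorial (C20 axial and anti to H5, C11 equatorial, hence 4aR,5S), and the tertiary C8 radical is then captured by a second Cp2TiCl and loses a methyl β-hydrogen to give the exocyclic alkene.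

Step 7
Reactants: 11 methyl (1R,4aR,5S,8aS)-5-(2-chloroethyl)-4a-(hydroxymethyl)-6-methylidenedecahydronaphthalene-1-carboxylate
Product: 13 methyl (1S,4aS,5S,8aR)-4a-[(acetyloxy)methyl]-5-(2-chloroethyl)-1-methyl-6-methylidenedecahydronaphthalene-1-carboxylate, via lithium alkoxide 12 (not isolated)
Conditions: LDA (2.4 equiv), THF–DMPU, −78 → −40 °C; MeI, −78 °C; then Ac2O, −78 → 0 °C
Reagents that add atoms: iodomethane (CI); acetic anhydride (CC(=O)OC(C)=O)
Why: The alkoxide/ester-enolate dianion is C-methylated from the equatorial α face because the axial C10–CH2OLi group blocks the β face (the usual axial-ester outcome for C4 ester enolates of trans-decalins, setting C4 as S), and the lithium alkoxide is then O-acetylated before it can lactonise onto the now 1,3-diaxial ester.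

Step 8
Reactants: 13 methyl (1S,4aS,5S,8aR)-4a-[(acetyloxy)methyl]-5-(2-chloroethyl)-1-methyl-6-methylidenedecahydronaphthalene-1-carboxylate; 14 3-bromofuran-2(5H)-one
Product: 16 methyl (1S,4aS,5S,8aR)-4a-[(acetyloxy)methyl]-1-methyl-6-methylidene-5-[2-(2-oxo-2,5-dihydrofuran-3-yl)ethyl]decahydronaphthalene-1-carboxylate, via alkylzinc chloride 15 (not isolated)
Conditions: Zn dust (TMSCl/1,2-dibromoethane-activated), Bu4NI (0.3 equiv), DMA, 80 °C; then 14, Pd(OAc)2 (3 mol %), SPhos, THF, 23–40 °C
Reagents that add atoms: none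
Why: Iodide-catalysed zinc insertion into the primary chloride gives an ester-tolerant alkylzinc that undergoes Negishi sp3–sp2 coupling with the α-bromobutenolide, installing the furanone without touching the stereocentres, the acetate or the exocyclic alkene.

**Compound list**
1 | 3-bromocyclohex-2-en-1-one | O=C1C=C(Br)CCC1 | starting material
2 | methyl 3-oxocyclohex-1-ene-1-carboxylate | COC(=O)C1=CC(=O)CCC1 | intermediate
3 | 4-bromobut-1-yne | C#CCCBr | starting material
4 | oxirane | C1CO1 | starting material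
5 | [(1E)-4-bromo-2-methylbut-1-en-1-yl]dimethylalumane | BrCC/C(C)=C/[Al](C)C | intermediate
6 | (3E)-6-bromo-4-methylhex-3-en-1-ol | BrCC/C(C)=C/CCO | intermediate
7 | (3E)-1-bromo-6-chloro-3-methylhex-3-ene | BrCC/C(C)=C/CCCl | intermediate
8 | methyl (1R)-3-{[diethoxy(methyl)silyl]oxy}cyclohex-2-ene-1-carboxylate | COC(=O)[C@@H]1CCCC(O[Si](C)(OCC)OCC)=C1 | intermediate
9 | methyl (1R,2S)-2-[(3E)-6-chloro-3-methylhex-3-en-1-yl]-3-oxocyclohexane-1-carboxylate | ClCC/C=C(\C)CC[C@H]1[C@H](C(=O)OC)CCCC1=O | intermediate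
10 | methyl (4S,5R)-4-[(3E)-6-chloro-3-methylhex-3-en-1-yl]-1-oxaspiro[2.5]octane-5-carboxylate (both C3 epimers) | ClCC/C=C(\C)CC[C@H]1[C@H](C(=O)OC)CCCC12CO2 | intermediate
11 | methyl (1R,4aR,5S,8aS)-5-(2-chloroethyl)-4a-(hydroxymethyl)-6-methylidenedecahydronaphthalene-1-carboxylate | C=C1CC[C@@H]2[C@](CO)(CCC[C@H]2C(=O)OC)[C@H]1CCCl | intermediate
12 | lithium alkoxide of methyl (1S,4aS,5S,8aR)-5-(2-chloroethyl)-4a-(hydroxymethyl)-1-methyl-6-methylidenedecahydronaphthalene-1-carboxylate | C=C1CC[C@@H]2[C@](C[O-])(CCC[C@]2(C)C(=O)OC)[C@H]1CCCl.[Li+] | intermediate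
13 | methyl (1S,4aS,5S,8aR)-4a-[(acetyloxy)methyl]-5-(2-chloroethyl)-1-methyl-6-methylidenedecahydronaphthalene-1-carboxylate | C=C1CC[C@@H]2[C@](COC(C)=O)(CCC[C@]2(C)C(=O)OC)[C@H]1CCCl | intermediate
14 | 3-bromofuran-2(5H)-one | O=C1OCC=C1Br | starting material
15 | methyl (1S,4aS,5S,8aR)-4a-[(acetyloxy)methyl]-5-[2-(chlorozincio)ethyl]-1-methyl-6-methylidenedecahydronaphthalene-1-carboxylate | C=C1CC[C@@H]2[C@](COC(C)=O)(CCC[C@]2(C)C(=O)OC)[C@H]1CC[Zn]Cl | intermediate
16 | methyl (1S,4aS,5S,8aR)-4a-[(acetyloxy)methyl]-1-methyl-6-methylidene-5-[2-(2-oxo-2,5-dihydrofuran-3-yl)ethyl]decahydronaphthalene-1-carboxylate | C=C1CC[C@@H]2[C@](COC(C)=O)(CCC[C@]2(C)C(=O)OC)[C@H]1CCC1=CCOC1=O | target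

**Totals**
Total step count: 8. Longest linear sequence: 7 (steps 2, 3, 4, 5, 6, 7, 8 from 4-bromobut-1-yne).

**Three steps most likely to fail, each with a fallback**

Step 4 (alkylation of a hindered enolate by an unactivated primary bromide; the C5 centre is epimerisable). The fallback sets out from 2 and comes back at 9. CBS reduction of 2 ((R)-Me-CBS, catecholborane, −78 °C) gives methyl (3S)-3-hydroxycyclohex-1-ene-1-carboxylate F1, and silylation (TBSCl, imidazole) gives methyl (3S)-3-[(tert-butyldimethylsilyl)oxy]cyclohex-1-ene-1-carboxylate F2. The Grignard reagent from 7, bromido[(3E)-6-chloro-3-methylhex-3-en-1-yl]magnesium F3 (Mg inserts only into C–Br), is added with CuI (10 mol %)/BF3·OEt2 at −78 °C anti to the silyloxy group. Equilibration of the ester with NaOMe/MeOH gives the all-equatorial methyl (1R,2S,3S)-3-[(tert-butyldimethylsilyl)oxy]-2-[(3E)-6-chloro-3-methylhex-3-en-1-yl]cyclohexane-1-carboxylate F4. TBAF gives methyl (1R,2S,3S)-2-[(3E)-6-chloro-3-methylhex-3-en-1-yl]-3-hydroxycyclohexane-1-carboxylate F5, and Dess–Martin oxidation gives 9.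

Step 6 (the C10 radical may be quenched to an allylic alcohol before it cyclises, or the alkene may form endocyclic). The fallback sets out from 10 and comes back at 11. Pyridinium bromide (CH2Cl2, −20 °C) opens the epoxide at the tertiary carbon to methyl (1R,2S)-3-bromo-2-[(3E)-6-chloro-3-methylhex-3-en-1-yl]-3-(hydroxymethyl)cyclohexane-1-carboxylate F6. Halogen-atom-transfer/cobaloxime photocatalysis (4CzIPN, Co(dmgH)2(py)Cl, Et3N, MeCN, blue LEDs) then generates the same C10 radical without titanium. After ring closure, Co(II) removes a methyl hydrogen from the C8 radical to give 11.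

Step 7 (the alkoxide may lactonise onto the axial ester before acetylation, or O-methylation may compete). The fallback sets out from 10 and comes back at 13. The ester is methylated before ring closure (LDA, MeI, −78 °C, electrophile anti to the C5 side chain) to give methyl (4S,5S)-4-[(3E)-6-chloro-3-methylhex-3-en-1-yl]-5-methyl-1-oxaspiro[2.5]octane-5-carboxylate F7. Cyclisation with Cp2TiCl as in step 6 gives methyl (1S,4aS,5S,8aR)-5-(2-chloroethyl)-4a-(hydroxymethyl)-1-methyl-6-methylidenedecahydronaphthalene-1-carboxylate F8, whose titanium alkoxide is acetylated in the same flask (Ac2O, pyridine, DMAP) to give 13.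

**Further compounds**
F1 | step 4 | methyl (3S)-3-hydroxycyclohex-1-ene-1-carboxylate | COC(=O)C1=C[C@@H](O)CCC1
F2 | step 4 | methyl (3S)-3-[(tert-butyldimethylsilyl)oxy]cyclohex-1-ene-1-carboxylate | COC(=O)C1=C[C@@H](O[Si](C)(C)C(C)(C)C)CCC1
F3 | step 4 | bromido[(3E)-6-chloro-3-methylhex-3-en-1-yl]magnesium | ClCC/C=C(\C)CC[Mg]Br
F4 | step 4 | methyl (1R,2S,3S)-3-[(tert-butyldimethylsilyl)oxy]-2-[(3E)-6-chloro-3-methylhex-3-en-1-yl]cyclohexane-1-carboxylate | ClCC/C=C(\C)CC[C@H]1[C@H](C(=O)OC)CCC[C@@H]1O[Si](C)(C)C(C)(C)C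
F5 | step 4 | methyl (1R,2S,3S)-2-[(3E)-6-chloro-3-methylhex-3-en-1-yl]-3-hydroxycyclohexane-1-carboxylate | ClCC/C=C(\C)CC[C@H]1[C@H](C(=O)OC)CCC[C@@H]1O
F6 | step 6 | methyl (1R,2S)-3-bromo-2-[(3E)-6-chloro-3-methylhex-3-en-1-yl]-3-(hydroxymethyl)cyclohexane-1-carboxylate (both C3 epimers) | ClCC/C=C(\C)CC[C@H]1[C@H](C(=O)OC)CCCC1(Br)CO
F7 | step 7 | methyl (4S,5S)-4-[(3E)-6-chloro-3-methylhex-3-en-1-yl]-5-methyl-1-oxaspiro[2.5]octane-5-carboxylate (both C3 epimers) | ClCC/C=C(\C)CC[C@H]1[C@@](C)(C(=O)OC)CCCC12CO2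
F8 | step 7 | methyl (1S,4aS,5S,8aR)-5-(2-chloroethyl)-4a-(hydroxymethyl)-1-methyl-6-methylidenedecahydronaphthalene-1-carboxylate | C=C1CC[C@@H]2[C@](CO)(CCC[C@]2(C)C(=O)OC)[C@H]1CCCl
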